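**Plan**

- Unit 1 is the 7-methoxyflavonol and unit 2 the 5,7-dihydroxyflavonol with the methoxylated ring B; each unit has rings A, C and B, and the two B rings are joined through the diaryl ether oxygen.
- Last cuts: the four benzyl ethers and both C3–OH bonds (the two flavone C2=C3 bonds are oxidised together). Ring C of unit 2 is cut at O1–C2 and C2–C3 (Baker–Venkataraman on a benzoate arm), ring C of unit 1 at O1–C2 (chalcone), ring A of unit 1 at C4a–C5.
- Enabling feature: ring A of unit 1 is a phloroglucinol whose only methyl ether sits at C7, para to the acylated C4a and between the C5 and C8a oxygens. 4-Methoxy-6-methyl-2-pyrone already holds this pattern (C4–OMe, C2 carbonyl, ring oxygen on C6), so lactone opening and Claisen closure give this ring with the ether in place.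
- Earlier cuts: the pyrone CH2–C(=O) bond (acyl imidazole plus lithiated pyrone), the styryl C=C (Knoevenagel–Doebner), the aryl–O bond of the diaryl ether on the side of unit 1 (SNAr).
- Forward order: diaryl ether between the two B rings, cinnamoyl arm, pyrone, ring A of unit 1, ring C of unit 1, then ring A of unit 2 attached through the ester arm and ring C of unit 2 closed, both C3 hydroxyls, debenzylation.
- Stereochemistry: the target has no stereocentre; the E styryl geometry comes from the Doebner condensation and disappears when ring C of unit 1 is aromatised.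

Key step: step 6

Remark: the bis-epoxide 19 formed in step 13 is a mixture of stereoisomers; this is of no consequence because both oxiranes open to planar flavonols in the same flask.

**Route**

Step 1
Reactants: 1 4-fluoro-3-hydroxybenzaldehyde
Product: 2 3-(benzyloxy)-4-fluorobenzaldehyde
Conditions: BnBr, K2CO3, DMF, rt
Reagents that add atoms: benzyl bromide, BrCc1ccccc1
Why: Williamson etherification masks the phenol, whose phenoxide would otherwise deactivate the ring towards the SNAr of step 2, with a group that is kept until the final hydrogenolysis.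

Step 2
Reactants: 2 3-(benzyloxy)-4-fluorobenzaldehyde; 3 methyl vanillate (methyl 4-hydroxy-3-methoxybenzoate)
Product: 4 methyl 4-[2-(benzyloxy)-4-formylphenoxy]-3-methoxybenzoate
Conditions: K2CO3, DMF, 120 °C
Reagents that add atoms: none
Why: SNAr displacement of the fluoride para to the formyl group by the vanillate phenoxide through a Meisenheimer adduct should form the diaryl ether that links the two B rings, the ester and benzyl ether being inert to carbonate.

Step 3
Reactants: 4 methyl 4-[2-(benzyloxy)-4-formylphenoxy]-3-methoxybenzoate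
Product: 5 (2E)-3-{3-(benzyloxy)-4-[2-methoxy-4-(methoxycarbonyl)phenoxy]phenyl}prop-2-enoic acid
Conditions: malonic acid, pyridine, piperidine (cat.), 90 °C; then aq. HCl
Reagents that add atoms: malonic acid, OC(=O)CC(=O)O
Why: Knoevenagel condensation in the Doebner modification, with decarboxylation of the alkylidene malonic acid, should give the thermodynamically preferred E-cinnamic acid while the methyl ester is untouched by the amine bases.

Step 4
Reactants: 5 (2E)-3-{3-(benzyloxy)-4-[2-methoxy-4-(methoxycarbonyl)phenoxy]phenyl}prop-2-enoic acid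
Product: 6 methyl 4-{2-(benzyloxy)-4-[(E)-3-(1H-imidazol-1-yl)-3-oxoprop-1-enyl]phenoxy}-3-methoxybenzoate
Conditions: CDI, THF, rt; concentration and rapid cold aqueous wash
Reagents that add atoms: 1,1'-carbonyldiimidazole (CDI), O=C(n1ccnc1)n1ccnc1
Why: CDI activation converts the acid into an isolable N-acylimidazole that is far more electrophilic than the methyl benzoate, and isolating it removes the free imidazole that would protonate the dienolate in step 5.

Step 5
Reactants: 6 methyl 4-{2-(benzyloxy)-4-[(E)-3-(1H-imidazol-1-yl)-3-oxoprop-1-enyl]phenoxy}-3-methoxybenzoate; 7 4-methoxy-6-methyl-2H-pyran-2-one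
Product: 8 methyl 4-{2-(benzyloxy)-4-[(E)-4-(4-methoxy-2-oxo-2H-pyran-6-yl)-3-oxobut-1-enyl]phenoxy}-3-methoxybenzoate
Conditions: 7 (2.2 equiv), LiN(iPr)2 (2.2 equiv), THF, −78 °C; then 6, −78 to −40 °C; aq. NH4Cl
Reagents that add atoms: none
Why: Deprotonation of the C6 methyl group gives the vinylogous lithium enolate, which should undergo Claisen-type C-acylation by the acyl imidazole at low temperature (1,2-attack of the hard enolate, the benzoate being much less reactive), the second equivalent of anion absorbing the acidic proton of the product.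

Step 6
Reactants: 8 methyl 4-{2-(benzyloxy)-4-[(E)-4-(4-methoxy-2-oxo-2H-pyran-6-yl)-3-oxobut-1-enyl]phenoxy}-3-methoxybenzoate
Product: 10 methyl 4-{2-(benzyloxy)-4-[(E)-3-(2,6-dihydroxy-4-methoxyphenyl)-3-oxoprop-1-enyl]phenoxy}-3-methoxybenzoate, via ring-opened dioxo ester 9 (not isolated)
Conditions: Mg(OMe)2 (5 equiv), MeOH/THF, reflux; then 1 M HCl
Reagents that add atoms: none
Why: Methoxide adds to the lactone carbonyl of 8 and the ring opens to the magnesium chelate of the 3-methoxy-5,7-dioxo-2-enoate 9, in which ester and chain stay cis on the enol ether double bond inherited from the pyrone. The methylene between the two ketones, the most acidic carbon, then attacks the ester carbonyl in a Claisen (Dieckmann-type) condensation; the methoxide taken up in the opening is expelled again and enolisation gives the benzene ring, with the new C4a–C5 bond and the former pyrone methoxy group para to the acyl carbon. The closest known reaction type is the base-induced conversion of 6-(2-oxoalkyl)-4-alkoxy-2-pyrones into acylphloroglucinol monoethers familiar from biomimetic polyketide chemistry. Ring A of unit 1 closes in a 6-(enolexo)-exo-trig mode at the ester carbonyl, the diketonate being the donor. No stereocentre is formed. The step needs Claisen folding to win over the aldol folding that would give a resorcylate; the magnesium chelate fixes the nucleophile at the central methylene, the enol ether keeps the ester α-carbon a non-nucleophilic vinylic CH, and the methyl benzoate is spared because methoxide exchange on it is degenerate.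

Step 7
Reactants: 10 methyl 4-{2-(benzyloxy)-4-[(E)-3-(2,6-dihydroxy-4-methoxyphenyl)-3-oxoprop-1-enyl]phenoxy}-3-methoxybenzoate
Product: 11 methyl 4-[2-(benzyloxy)-4-(5-hydroxy-7-methoxy-4-oxo-4H-chromen-2-yl)phenoxy]-3-methoxybenzoate
Conditions: I2 (10 mol%), DMSO, 120 °C
Reagents that add atoms: none
Why: Iodine-catalysed oxidative cyclisation of a 2'-hydroxychalcone in DMSO (oxa-Michael closure, α-iodination, loss of HI, reoxidation of HI by DMSO) should close ring C of unit 1 at the O1–C2 bond without regiochemical choice because the two phenols are equivalent, and any flavanone already formed from 10 is oxidised to the same flavone.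

Step 8
Reactants: 11 methyl 4-[2-(benzyloxy)-4-(5-hydroxy-7-methoxy-4-oxo-4H-chromen-2-yl)phenoxy]-3-methoxybenzoate
Product: 12 methyl 4-{2-(benzyloxy)-4-[5-(benzyloxy)-7-methoxy-4-oxo-4H-chromen-2-yl]phenoxy}-3-methoxybenzoate
Conditions: BnBr, K2CO3, DMF, 70 °C
Reagents that add atoms: benzyl bromide, BrCc1ccccc1
Why: Williamson benzylation of the chelated 5-hydroxyl, which needs heating, removes the hydrogen bond that would retard the later dioxirane epoxidation and the acidic proton that would interfere with the base-mediated step 12.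

Step 9
Reactants: 12 methyl 4-{2-(benzyloxy)-4-[5-(benzyloxy)-7-methoxy-4-oxo-4H-chromen-2-yl]phenoxy}-3-methoxybenzoate
Product: 13 4-{2-(benzyloxy)-4-[5-(benzyloxy)-7-methoxy-4-oxo-4H-chromen-2-yl]phenoxy}-3-methoxybenzoic acid
Conditions: LiOH·H2O, THF/H2O, rt; then 1 M HCl
Reagents that add atoms: lithium hydroxide, [Li+].[OH-]
Why: Saponification of the methyl ester at room temperature should leave the fully etherified flavone intact, any reversible opening of the pyranone being undone on acidification.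

Step 10
Reactants: 14 1-(2,4,6-trihydroxyphenyl)ethanone
Product: 15 1-[2,4-bis(benzyloxy)-6-hydroxyphenyl]ethanone
Conditions: BnBr (2 equiv), K2CO3, DMF, 0 °C to rt
Reagents that add atoms: benzyl bromide, BrCc1ccccc1
Why: Williamson benzylation stops at the dibenzyl ether because the remaining ortho hydroxyl is deactivated by chelation to the acetyl carbonyl, leaving exactly the phenol needed for the ester of step 11.

Step 11
Reactants: 13 4-{2-(benzyloxy)-4-[5-(benzyloxy)-7-methoxy-4-oxo-4H-chromen-2-yl]phenoxy}-3-methoxybenzoic acid; 15 1-[2,4-bis(benzyloxy)-6-hydroxyphenyl]ethanone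
Product: 16 2-acetyl-3,5-bis(benzyloxy)phenyl 4-{2-(benzyloxy)-4-[5-(benzyloxy)-7-methoxy-4-oxo-4H-chromen-2-yl]phenoxy}-3-methoxybenzoate
Conditions: DCC, DMAP (cat.), CH2Cl2, rt
Reagents that add atoms: none
Why: Steglich esterification through the O-acylisourea and the acylpyridinium ion is the standard way to acylate a chelated 2-hydroxyacetophenone under neutral conditions that spare the flavone and the benzyl ethers.

Step 12
Reactants: 16 2-acetyl-3,5-bis(benzyloxy)phenyl 4-{2-(benzyloxy)-4-[5-(benzyloxy)-7-methoxy-4-oxo-4H-chromen-2-yl]phenoxy}-3-methoxybenzoate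
Product: 18 5,7-bis(benzyloxy)-2-(4-{2-(benzyloxy)-4-[5-(benzyloxy)-7-methoxy-4-oxo-4H-chromen-2-yl]phenoxy}-3-methoxyphenyl)-4H-chromen-4-one, via 1,3-diketone 17 (not isolated)
Conditions: LiN(SiMe3)2 (3 equiv), THF, −78 to 0 °C; AcOH quench; then p-TsOH·H2O (cat.), toluene, 90 °C
Reagents that add atoms: none
Why: Baker–Venkataraman rearrangement (intramolecular acyl transfer from the phenol oxygen to the acetyl enolate carbon, forming C2–C3 of unit 2) followed by acid-catalysed cyclodehydration of the 2-hydroxyaryl 1,3-diketone closes ring C of unit 2 at the O1–C2 bond, the non-nucleophilic amide base and the mild sulfonic acid sparing the first flavone and the benzyl ethers.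

Step 13
Reactants: 18 5,7-bis(benzyloxy)-2-(4-{2-(benzyloxy)-4-[5-(benzyloxy)-7-methoxy-4-oxo-4H-chromen-2-yl]phenoxy}-3-methoxyphenyl)-4H-chromen-4-one
Product: 20 5,7-bis(benzyloxy)-2-(4-{2-(benzyloxy)-4-[5-(benzyloxy)-3-hydroxy-7-methoxy-4-oxo-4H-chromen-2-yl]phenoxy}-3-methoxyphenyl)-3-hydroxy-4H-chromen-4-one, via bis(2,3-epoxide) 19 (not isolated)
Conditions: DMDO (excess, acetone solution), CH2Cl2, 0 °C to rt; then p-TsOH·H2O (cat.), CH2Cl2, rt
Reagents that add atoms: dimethyldioxirane (DMDO), CC1(C)OO1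
Why: Dioxirane epoxidation of the C2=C3 bond of 5-O-protected flavones, followed by acid-induced oxirane opening at C2 and loss of the C3 proton, is the established flavone-to-flavonol oxidation and should install both C3 hydroxyls in one operation.

Step 14
Reactants: 20 5,7-bis(benzyloxy)-2-(4-{2-(benzyloxy)-4-[5-(benzyloxy)-3-hydroxy-7-methoxy-4-oxo-4H-chromen-2-yl]phenoxy}-3-methoxyphenyl)-3-hydroxy-4H-chromen-4-one
Product: 21 2-{4-[4-(3,5-dihydroxy-7-methoxy-4-oxo-4H-chromen-2-yl)-2-hydroxyphenoxy]-3-methoxyphenyl}-3,5,7-trihydroxy-4H-chromen-4-one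
Conditions: H2 (1 atm), 10% Pd/C, THF/MeOH, rt
Reagents that add atoms: none
Why: Catalytic hydrogenolysis should cleave the four aryl benzyl ethers while the methyl ethers, the diaryl ether and the tetrasubstituted, chelated flavonol double bonds are retained.

**Compound list**

1 | 4-fluoro-3-hydroxybenzaldehyde | O=Cc1ccc(F)c(O)c1 | starting material
2 | 3-(benzyloxy)-4-fluorobenzaldehyde | O=Cc1ccc(F)c(OCc2ccccc2)c1 | intermediate
3 | methyl vanillate (methyl 4-hydroxy-3-methoxybenzoate) | COC(=O)c1ccc(O)c(OC)c1 | starting material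
4 | methyl 4-[2-(benzyloxy)-4-formylphenoxy]-3-methoxybenzoate | COC(=O)c1ccc(Oc2ccc(C=O)cc2OCc2ccccc2)c(OC)c1 | intermediate
5 | (2E)-3-{3-(benzyloxy)-4-[2-methoxy-4-(methoxycarbonyl)phenoxy]phenyl}prop-2-enoic acid | COC(=O)c1ccc(Oc2ccc(/C=C/C(=O)O)cc2OCc2ccccc2)c(OC)c1 | intermediate
6 | methyl 4-{2-(benzyloxy)-4-[(E)-3-(1H-imidazol-1-yl)-3-oxoprop-1-enyl]phenoxy}-3-methoxybenzoate | COC(=O)c1ccc(Oc2ccc(/C=C/C(=O)n3ccnc3)cc2OCc2ccccc2)c(OC)c1 | intermediate
7 | 4-methoxy-6-methyl-2H-pyran-2-one | COC1=CC(=O)OC(C)=C1 | starting material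
8 | methyl 4-{2-(benzyloxy)-4-[(E)-4-(4-methoxy-2-oxo-2H-pyran-6-yl)-3-oxobut-1-enyl]phenoxy}-3-methoxybenzoate | COC1=CC(=O)OC(CC(=O)/C=C/c2ccc(Oc3ccc(C(=O)OC)cc3OC)c(OCc3ccccc3)c2)=C1 | intermediate
9 | methyl (2E,8E)-9-{3-(benzyloxy)-4-[2-methoxy-4-(methoxycarbonyl)phenoxy]phenyl}-3-methoxy-5,7-dioxonona-2,8-dienoate (present as its magnesium chelate) | COC(=O)/C=C(\CC(=O)CC(=O)/C=C/c1ccc(Oc2ccc(C(=O)OC)cc2OC)c(OCc2ccccc2)c1)OC | intermediate
10 | methyl 4-{2-(benzyloxy)-4-[(E)-3-(2,6-dihydroxy-4-methoxyphenyl)-3-oxoprop-1-enyl]phenoxy}-3-methoxybenzoate | COc1cc(O)c(C(=O)/C=C/c2ccc(Oc3ccc(C(=O)OC)cc3OC)c(OCc3ccccc3)c2)c(O)c1 | intermediate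
11 | methyl 4-[2-(benzyloxy)-4-(5-hydroxy-7-methoxy-4-oxo-4H-chromen-2-yl)phenoxy]-3-methoxybenzoate | COC(=O)c1ccc(Oc2ccc(-c3cc(=O)c4c(O)cc(OC)cc4o3)cc2OCc2ccccc2)c(OC)c1 | intermediate
12 | methyl 4-{2-(benzyloxy)-4-[5-(benzyloxy)-7-methoxy-4-oxo-4H-chromen-2-yl]phenoxy}-3-methoxybenzoate | COC(=O)c1ccc(Oc2ccc(-c3cc(=O)c4c(OCc5ccccc5)cc(OC)cc4o3)cc2OCc2ccccc2)c(OC)c1 | intermediate
13 | 4-{2-(benzyloxy)-4-[5-(benzyloxy)-7-methoxy-4-oxo-4H-chromen-2-yl]phenoxy}-3-methoxybenzoic acid | OC(=O)c1ccc(Oc2ccc(-c3cc(=O)c4c(OCc5ccccc5)cc(OC)cc4o3)cc2OCc2ccccc2)c(OC)c1 | intermediate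
14 | 1-(2,4,6-trihydroxyphenyl)ethanone | CC(=O)c1c(O)cc(O)cc1O | starting material
15 | 1-[2,4-bis(benzyloxy)-6-hydroxyphenyl]ethanone | CC(=O)c1c(O)cc(OCc2ccccc2)cc1OCc1ccccc1 | intermediate
16 | 2-acetyl-3,5-bis(benzyloxy)phenyl 4-{2-(benzyloxy)-4-[5-(benzyloxy)-7-methoxy-4-oxo-4H-chromen-2-yl]phenoxy}-3-methoxybenzoate | CC(=O)c1c(OC(=O)c2ccc(Oc3ccc(-c4cc(=O)c5c(OCc6ccccc6)cc(OC)cc5o4)cc3OCc3ccccc3)c(OC)c2)cc(OCc2ccccc2)cc1OCc1ccccc1 | intermediate
17 | 1-[2,4-bis(benzyloxy)-6-hydroxyphenyl]-3-(4-{2-(benzyloxy)-4-[5-(benzyloxy)-7-methoxy-4-oxo-4H-chromen-2-yl]phenoxy}-3-methoxyphenyl)propane-1,3-dione | O=C(CC(=O)c1ccc(Oc2ccc(-c3cc(=O)c4c(OCc5ccccc5)cc(OC)cc4o3)cc2OCc2ccccc2)c(OC)c1)c1c(O)cc(OCc2ccccc2)cc1OCc1ccccc1 | intermediate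
18 | 5,7-bis(benzyloxy)-2-(4-{2-(benzyloxy)-4-[5-(benzyloxy)-7-methoxy-4-oxo-4H-chromen-2-yl]phenoxy}-3-methoxyphenyl)-4H-chromen-4-one | COc1cc(OCc2ccccc2)c2c(=O)cc(-c3ccc(Oc4ccc(-c5cc(=O)c6c(OCc7ccccc7)cc(OCc7ccccc7)cc6o5)cc4OC)c(OCc4ccccc4)c3)oc2c1 | intermediate
19 | bis(2,3-epoxide) of 18, an oxirane across C2–C3 of each chromenone unit (mixture of stereoisomers) | COc1cc(OCc2ccccc2)c2c(c1)OC1(c3ccc(Oc4ccc(C56OC5C(=O)c5c(OCc7ccccc7)cc(OCc7ccccc7)cc5O6)cc4OC)c(OCc4ccccc4)c3)OC1C2=O | intermediate
20 | 5,7-bis(benzyloxy)-2-(4-{2-(benzyloxy)-4-[5-(benzyloxy)-3-hydroxy-7-methoxy-4-oxo-4H-chromen-2-yl]phenoxy}-3-methoxyphenyl)-3-hydroxy-4H-chromen-4-one | COc1cc(OCc2ccccc2)c2c(=O)c(O)c(-c3ccc(Oc4ccc(-c5oc6cc(OCc7ccccc7)cc(OCc7ccccc7)c6c(=O)c5O)cc4OC)c(OCc4ccccc4)c3)oc2c1 | intermediate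
21 | 2-{4-[4-(3,5-dihydroxy-7-methoxy-4-oxo-4H-chromen-2-yl)-2-hydroxyphenoxy]-3-methoxyphenyl}-3,5,7-trihydroxy-4H-chromen-4-one (no stereocentre) | COc1cc(O)c2c(=O)c(O)c(-c3ccc(Oc4ccc(-c5oc6cc(O)cc(O)c6c(=O)c5O)cc4OC)c(O)c3)oc2c1 | target

**Step count**

Total: 14 steps. Longest linear sequence: 13 steps (steps 1 to 9 and 11 to 14, from 1 to 21); step 10 is a one-step side branch.

**Steps most likely to fail, with fallbacks**

Step 5. The acylation may stall through proton transfer from the acidic product to the dienolate. It may also be diverted by conjugate addition to the enoyl imidazole, by attack on the benzoate ester, or by metalation of the pyrone ring instead of the methyl group. The fallback sets out from aldehyde 4 and comes back at 8, replacing the acylation by an aldehyde addition and an oxidation. Wittig homologation of 4 with Ph3P=CHCHO (toluene, 80 °C) should give methyl 4-{2-(benzyloxy)-4-[(E)-3-oxoprop-1-enyl]phenoxy}-3-methoxybenzoate F3. One equivalent of lithiated 7 (LiN(iPr)2, THF, −78 °C) should add 1,2 to the far more electrophilic aldehyde to give the racemic allylic alcohol methyl 4-{2-(benzyloxy)-4-[(E)-3-hydroxy-4-(4-methoxy-2-oxo-2H-pyran-6-yl)but-1-enyl]phenoxy}-3-methoxybenzoate F4. Oxidation of this allylic alcohol with MnO2 in CH2Cl2 should then deliver 8.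

Step 6. The opened chain may fold by the aldol path to a resorcylate, or methoxide may add to the enone and the material may be lost to retro-Claisen cleavage, instead of the Claisen closure. The fallback sets out from aldehyde 4 and comes back at 10; the phloroglucinol ring of unit 1 is then bought instead of built. Commercial 1-(2,6-dihydroxy-4-methoxyphenyl)ethanone is protected (MOMCl, NaH, DMF) as 1-[4-methoxy-2,6-bis(methoxymethoxy)phenyl]ethanone F1. Claisen–Schmidt condensation of F1 with 4 (NaOMe, MeOH, rt, conditions under which the methyl ester is safe) should give methyl 4-{2-(benzyloxy)-4-[(E)-3-[4-methoxy-2,6-bis(methoxymethoxy)phenyl]-3-oxoprop-1-enyl]phenoxy}-3-methoxybenzoate F2. Acetal cleavage (HCl, MeOH/THF, 50 °C) should release 10; any flavanone formed alongside is converted in step 7 as before.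

Step 13. The double epoxidation of two electron-poor C2=C3 bonds may remain incomplete, or the dioxirane may instead oxidise benzylic C–H bonds and the electron-rich aryl ether rings. The fallback sets out from 18 and comes back at 20, replacing electrophilic oxidation by metalation. Twofold C3 lithiation of 18 (LiN(iPr)2, THF, −78 °C) and trapping with B(OMe)3 should give the 3,3'-bis(dimethoxyboryl) derivative of 18 F5, which carries a dimethoxyboryl group at C3 of each chromenone unit and is not isolated. Oxidation with H2O2/AcOH should convert both C–B bonds into the C3 hydroxyls of 20.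

**Further compounds**

F1 | step 6 | 1-[4-methoxy-2,6-bis(methoxymethoxy)phenyl]ethanone | CC(=O)c1c(OCOC)cc(OC)cc1OCOC
F2 | step 6 | methyl 4-{2-(benzyloxy)-4-[(E)-3-[4-methoxy-2,6-bis(methoxymethoxy)phenyl]-3-oxoprop-1-enyl]phenoxy}-3-methoxybenzoate | COCOc1cc(OC)cc(OCOC)c1C(=O)/C=C/c1ccc(Oc2ccc(C(=O)OC)cc2OC)c(OCc2ccccc2)c1
F3 | step 5 | methyl 4-{2-(benzyloxy)-4-[(E)-3-oxoprop-1-enyl]phenoxy}-3-methoxybenzoate | COC(=O)c1ccc(Oc2ccc(/C=C/C=O)cc2OCc2ccccc2)c(OC)c1
F4 | step 5 | methyl 4-{2-(benzyloxy)-4-[(E)-3-hydroxy-4-(4-methoxy-2-oxo-2H-pyran-6-yl)but-1-enyl]phenoxy}-3-methoxybenzoate (racemic) | COC1=CC(=O)OC(CC(O)/C=C/c2ccc(Oc3ccc(C(=O)OC)cc3OC)c(OCc3ccccc3)c2)=C1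
F5 | step 13 | 3,3'-bis(dimethoxyboryl) derivative of 18 (a dimethoxyboryl group at C3 of each chromenone unit) | COc1cc(OCc2ccccc2)c2c(=O)c(B(OC)OC)c(-c3ccc(Oc4ccc(-c5oc6cc(OCc7ccccc7)cc(OCc7ccccc7)c6c(=O)c5B(OC)OC)cc4OC)c(OCc4ccccc4)c3)oc2c1
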